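The plan hinges on disconnecting the C1–C2 bond of ring A in the cis-fused octalin. C1 bears the acyl carbon and the C3=C4 double bond lies γ,δ to it, so this bond can arise from a [3,3] shift of an ester enolate whose allylic C–O bond was at C4. A cis-fused six-membered lactone that links C1 and C4 across the ring B cyclohexane and carries a (Z)-propenyl group on C4 is the precursor: its Ireland–Claisen rearrangement builds ring A, frees the C1 carboxyl and fixes C1 and C2 at once. The derived aldehyde is then attached to C3 of a pyridine already bearing the oxygenated cyclohexene at C5.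

Key step: step 9

Locants: the decalin is numbered as 1,2,4a,5,6,7,8,8a-octahydronaphthalene (acyl carbon on C1, methyl on C2, alkene C3=C4); the cyclohexane unit on pyridine C5 is numbered C1' (attached carbon) to C6', with C4' the secondary carbinol and C5', C6' the alkene or epoxide carbons.

Assumption: quinidine is taken as the alkaloid that delivers the (1R,2S) half-ester, and the oxazaborolidine enantiomers are assigned by the usual model (alkynyl as small, alkenyl as large ketone substituent); should a sense prove opposite, the pseudo-enantiomeric alkaloid or the antipodal catalyst would be used.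

Step 1
Reactants: 1 cis-cyclohexane-1,2-dicarboxylic anhydride (meso)
Product: 2 (1R,2S)-2-(methoxycarbonyl)cyclohexane-1-carboxylic acid
Conditions: quinidine (1.1 equiv), MeOH, toluene/CCl4, −55 °C
Reagents that add atoms: methanol (CO)
Why: Alkaloid-mediated desymmetrising methanolysis of a meso anhydride, in which the quinidine-bound methanol opens one of the two enantiotopic carbonyl groups and so sets both ring carbons (later C8a and C4a) as the (1R,2S) half-ester.

Step 2
Reactants: 2 (1R,2S)-2-(methoxycarbonyl)cyclohexane-1-carboxylic acid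
Product: 4 methyl (1S,2R)-2-(diazoacetyl)cyclohexane-1-carboxylate, via isobutyl carbonic mixed anhydride 3 (not isolated)
Conditions: i-BuOCOCl, N-methylmorpholine, THF, −15 °C; then CH2N2, Et2O, 0 °C
Reagents that add atoms: diazomethane (C=[N+]=[N-])
Why: First half of an Arndt–Eistert homologation, in which the acid is activated cold as a mixed anhydride (so that the cis half-ester neither epimerises nor re-closes to the meso anhydride) and acylates diazomethane with the stereocentres untouched.

Step 3
Reactants: 4 methyl (1S,2R)-2-(diazoacetyl)cyclohexane-1-carboxylate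
Product: 6 methyl (1S,2S)-2-(2-tert-butoxy-2-oxoethyl)cyclohexane-1-carboxylate, via ketene 5 (not isolated)
Conditions: PhCO2Ag (cat.), Et3N, t-BuOH, 50 °C, dark
Reagents that add atoms: tert-butanol (CC(C)(C)O)
Why: Wolff rearrangement, in which loss of N2 and a 1,2-shift of the ring carbon with retention give a ketene that tert-butanol traps, so the two esters become distinguishable (tert-butyl versus methyl).

Step 4
Reactants: 6 methyl (1S,2S)-2-(2-tert-butoxy-2-oxoethyl)cyclohexane-1-carboxylate
Product: 7 tert-butyl 2-[(1S,2S)-2-[methoxy(methyl)carbamoyl]cyclohexyl]acetate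
Conditions: MeNH(OMe)·HCl, i-PrMgCl, THF, −20 °C
Reagents that add atoms: N,O-dimethylhydroxylamine hydrochloride (CNOC.Cl)
Why: Weinreb amidation with the magnesium amide of N,O-dimethylhydroxylamine, which attacks the methyl ester and spares the hindered tert-butyl ester, the low temperature keeping the cis α-stereocentre.

Step 5
Reactants: 7 tert-butyl 2-[(1S,2S)-2-[methoxy(methyl)carbamoyl]cyclohexyl]acetate; 8 1-propynylmagnesium bromide
Product: 9 tert-butyl 2-[(1S,2S)-2-(but-2-ynoyl)cyclohexyl]acetate
Conditions: THF, 0 °C; cold 1 M HCl quench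
Reagents that add atoms: none
Why: Weinreb ketone synthesis, in which the chelated tetrahedral adduct stops after one addition and the cold acidic quench removes the liberated amine before it can add to the ynone or epimerise the α-centre.

Step 6
Reactants: 9 tert-butyl 2-[(1S,2S)-2-(but-2-ynoyl)cyclohexyl]acetate
Product: 10 tert-butyl 2-[(1S,2S)-2-[(1R)-1-hydroxybut-2-yn-1-yl]cyclohexyl]acetate
Conditions: (R)-2-methyl-CBS-oxazaborolidine, BH3·SMe2, THF, −30 °C
Reagents that add atoms: none
Why: Corey–Bakshi–Shibata reduction under reagent control, in which the branched ring carbon acts as the large and the linear propynyl group as the small substituent, so the (R)-catalyst should deliver hydride to give the (R)-carbinol, the future C4 stereocentre.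

Step 7
Reactants: 10 tert-butyl 2-[(1S,2S)-2-[(1R)-1-hydroxybut-2-yn-1-yl]cyclohexyl]acetate
Product: 12 (1R,4aS,8aS)-1-(prop-1-yn-1-yl)octahydro-3H-isochromen-3-one (cis-fused δ-lactone), via hydroxy acid 11 (not isolated)
Conditions: TFA, CH2Cl2, 0 °C → rt
Reagents that add atoms: none
Why: Acidolysis of the tert-butyl ester followed by acid-catalysed lactonisation of the δ-hydroxy acid, done at the propargylic stage because a propargylic carbinol does not ionise as an allylic one could, and with the carbinol centre retained because the acyl C–O bond is the one formed.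

Step 8
Reactants: 12 (1R,4aS,8aS)-1-(prop-1-yn-1-yl)octahydro-3H-isochromen-3-one
Product: 13 (1S,4aS,8aS)-1-[(Z)-prop-1-en-1-yl]octahydro-3H-isochromen-3-one (hydrogens at the carbinol carbon and at both ring-fusion carbons all cis)
Conditions: H2 (1 atm), Pd/CaCO3 poisoned with Pb(OAc)2 (Lindlar catalyst), quinoline, EtOAc, rt
Reagents that add atoms: none
Why: Lindlar semi-hydrogenation adds H2 syn to the alkyne and stops at the (Z)-alkene, fixing the geometry that is later translated into C2, while the lactone and the stereocentres are inert.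

Step 9
Reactants: 13 (1S,4aS,8aS)-1-[(Z)-prop-1-en-1-yl]octahydro-3H-isochromen-3-one
Product: 16 (1R,2S,4aR,8aR)-2-methyl-1,2,4a,5,6,7,8,8a-octahydronaphthalene-1-carboxylic acid, via silyl ketene acetal 14 (not isolated), via silyl ester 15 (not isolated)
Conditions: LiN(i-Pr)2, TBSCl, HMPA, THF, −78 °C → rt; toluene, 110 °C; then 1 M HCl, THF
Reagents that add atoms: none
Why: Deprotonation of the lactone and O-silylation give the cyclic silyl ketene acetal 14, whose geometry is dictated by the ring, and on heating its α-carbon (C1) bonds to the terminal propenyl carbon (C2) while the C4–O bond breaks in a concerted suprafacial [3,3] shift, an Ireland–Claisen rearrangement. The closest known reaction type is the ring contraction of alkenyl lactone silyl ketene acetals to cycloalkene carboxylic acids. Ring A closes as a six-membered carbocycle by sigmatropic C1–C2 bond formation inside a bicyclo[2.2.2]octene-like boat, because the C4a–C8a link between the two termini excludes a chair, and the lactone ring opens in the same event. C1 is controlled by the C4 carbinol configuration: the propenyl group can reach C1 only on its own face of the lactone, which leaves the carboxyl cis to H8a and trans to C8. C2 is controlled by the (Z)-alkene geometry, whose methyl group lies on the tether side of the boat and therefore ends trans to the carboxyl. The only selectivity required is boat over chair, which the two-carbon tether secures, and the cis ring fusion is carried through untouched.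

Step 10
Reactants: 16 (1R,2S,4aR,8aR)-2-methyl-1,2,4a,5,6,7,8,8a-octahydronaphthalene-1-carboxylic acid
Product: 17 [(1R,2S,4aR,8aR)-2-methyl-1,2,4a,5,6,7,8,8a-octahydronaphthalen-1-yl]methanol
Conditions: LiAlH4, THF, 0 °C → rt
Reagents that add atoms: none
Why: Hydride reduction of the carboxylic acid to the primary alcohol, which affects no stereocentre and leaves the isolated alkene alone.

Step 11
Reactants: 17 [(1R,2S,4aR,8aR)-2-methyl-1,2,4a,5,6,7,8,8a-octahydronaphthalen-1-yl]methanol
Product: 18 (1R,2S,4aR,8aR)-2-methyl-1,2,4a,5,6,7,8,8a-octahydronaphthalene-1-carbaldehyde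
Conditions: Dess–Martin periodinane, NaHCO3, CH2Cl2, 0 °C → rt
Reagents that add atoms: none
Why: Dess–Martin oxidation under buffered conditions should give the aldehyde without epimerising C1, whose formyl group is in any case trans to both neighbouring substituents (the more stable arrangement).

Step 12
Reactants: 19 5-bromo-2,4-dichloropyridine
Product: 21 5-bromo-2,4-bis[2-(trimethylsilyl)ethoxy]pyridine, via 5-bromo-2-chloro-4-[2-(trimethylsilyl)ethoxy]pyridine 20 (not isolated)
Conditions: Me3SiCH2CH2OH, NaH, DMF, 0 → 80 °C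
Reagents that add atoms: 2-(trimethylsilyl)ethanol (C[Si](C)(C)CCO)
Why: Double nucleophilic aromatic substitution (addition–elimination), in which the alkoxide displaces the 4- and then the 2-chloride, both activated by the ring nitrogen, while the unactivated 5-bromide is kept for metalation.

Step 13
Reactants: 22 1,4-dioxaspiro[4.5]dec-6-en-8-one
Product: 23 (8R)-1,4-dioxaspiro[4.5]dec-6-en-8-ol
Conditions: (S)-2-methyl-CBS-oxazaborolidine, BH3·SMe2, THF, −30 °C
Reagents that add atoms: none
Why: Corey–Bakshi–Shibata 1,2-reduction of the enone, in which the alkenyl side acts as the large substituent so that the (S)-catalyst should give the (R)-allylic alcohol, the future C4' stereocentre.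

Step 14
Reactants: 23 (8R)-1,4-dioxaspiro[4.5]dec-6-en-8-ol
Product: 24 (8R)-8-[(4-methoxybenzyl)oxy]-1,4-dioxaspiro[4.5]dec-6-ene
Conditions: NaH, PMBCl, n-Bu4NI (cat.), DMF, 0 °C → rt
Reagents that add atoms: 4-methoxybenzyl chloride (COc1ccc(CCl)cc1)
Why: Williamson etherification of the sodium alkoxide with the benzylic chloride, which does not involve the carbinol stereocentre.

Step 15
Reactants: 24 (8R)-8-[(4-methoxybenzyl)oxy]-1,4-dioxaspiro[4.5]dec-6-ene
Product: 25 (4R)-4-[(4-methoxybenzyl)oxy]cyclohex-2-en-1-one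
Conditions: 1 M HCl, THF, 0 °C → rt
Reagents that add atoms: water (O)
Why: Acid-catalysed ketal hydrolysis unmasks the enone, the mild aqueous acid leaving the allylic PMB ether and the γ-stereocentre intact.

Step 16
Reactants: 25 (4R)-4-[(4-methoxybenzyl)oxy]cyclohex-2-en-1-one
Product: 26 (2S,3S,4R)-2,3-epoxy-4-[(4-methoxybenzyl)oxy]cyclohexan-1-one (epoxide trans to the ether)
Conditions: 30% H2O2, NaOH (cat.), MeOH, 0 °C
Reagents that add atoms: hydrogen peroxide (OO)
Why: Weitz–Scheffer nucleophilic epoxidation, in which hydroperoxide adds in conjugate fashion to the enone face opposite the C4 ether and the enolate closes the oxirane, giving the trans epoxy ketone.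

Step 17
Reactants: 21 5-bromo-2,4-bis[2-(trimethylsilyl)ethoxy]pyridine; 26 (2S,3S,4R)-2,3-epoxy-4-[(4-methoxybenzyl)oxy]cyclohexan-1-one
Product: 29 5-[(1'S,4'R,5'S,6'S)-5',6'-epoxy-4'-(4-methoxybenzyloxy)-1'-(triethylsilyloxy)cyclohexyl]-2,4-bis[2-(trimethylsilyl)ethoxy]pyridine (epoxide cis to the silyloxy group and trans to the PMB ether), via aryllithium 27 (not isolated), via lithium alkoxide 28 (not isolated)
Conditions: n-BuLi, THF, −78 °C; add 26; then TESOTf, 2,6-lutidine, −78 → −40 °C
Reagents that add atoms: triethylsilyl trifluoromethanesulfonate (CC[Si](CC)(CC)OS(=O)(=O)C(F)(F)F)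
Why: Bromine–lithium exchange followed by 1,2-addition of the aryllithium to the α,β-epoxy ketone from the face opposite the oxirane oxygen sets C1' with its oxygen cis to the epoxide and trans to the C4' ether, and the tertiary alkoxide is trapped as its triethylsilyl ether.

Step 18
Reactants: 29 5-[(1'S,4'R,5'S,6'S)-5',6'-epoxy-4'-(4-methoxybenzyloxy)-1'-(triethylsilyloxy)cyclohexyl]-2,4-bis[2-(trimethylsilyl)ethoxy]pyridine
Product: 30 5-[(1'R,4'R)-4'-(4-methoxybenzyloxy)-1'-(triethylsilyloxy)cyclohex-5'-en-1'-yl]-2,4-bis[2-(trimethylsilyl)ethoxy]pyridine (alkene C5'=C6', the two oxygens trans)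
Conditions: Cp2TiCl2, Zn dust, THF, rt
Reagents that add atoms: none
Why: Nugent–RajanBabu deoxygenation, in which Cp2TiCl (trivalent titanium) opens the epoxide by single-electron transfer, a second equivalent captures the β-titanoxy radical and syn-elimination of the titanium oxide gives the ring alkene, which can only be cis, with C1' and C4' untouched.

Step 19
Reactants: 30 5-[(1'R,4'R)-4'-(4-methoxybenzyloxy)-1'-(triethylsilyloxy)cyclohex-5'-en-1'-yl]-2,4-bis[2-(trimethylsilyl)ethoxy]pyridine; 18 (1R,2S,4aR,8aR)-2-methyl-1,2,4a,5,6,7,8,8a-octahydronaphthalene-1-carbaldehyde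
Product: 32 secondary carbinol in which pyridine C3 of 30 is bonded to the former formyl carbon of 18 (mixture of epimers at the new carbinol carbon), via 3-lithiopyridine 31 (not isolated)
Conditions: n-BuLi, THF, −78 → −20 °C; then 18, −78 °C
Reagents that add atoms: none
Why: Directed ortho-lithiation at C3, the position flanked by the two alkoxy groups, followed by 1,2-addition to the aldehyde, the new carbinol centre being irrelevant because it is oxidised in the next step.

Step 20
Reactants: 32 secondary carbinol (epimer mixture)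
Product: 33 3-acylpyridine: [(1R,2S,4aR,8aR)-2-methyl-1,2,4a,5,6,7,8,8a-octahydronaphthalen-1-yl] ketone of 5-[(1'R,4'R)-4'-(4-methoxybenzyloxy)-1'-(triethylsilyloxy)cyclohex-5'-en-1'-yl]-2,4-bis[2-(trimethylsilyl)ethoxy]pyridin-3-yl
Conditions: Dess–Martin periodinane, NaHCO3, CH2Cl2, rt
Reagents that add atoms: none
Why: Dess–Martin oxidation of the secondary carbinol to the aryl ketone under buffered conditions, to which the silyl ethers, the PMB ether and both alkenes are inert and under which C1 stays in its stable trans,trans arrangement.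

Step 21
Reactants: 33 3-acylpyridine with the C4' PMB ether
Product: 34 the corresponding C4' allylic alcohol (1'R,4'R)
Conditions: DDQ, CH2Cl2/pH 7 buffer, 0 °C
Reagents that add atoms: none
Why: Oxidative PMB cleavage by DDQ (hydride abstraction from the electron-rich benzyl ether, then hydrolysis) frees the C4' allylic alcohol without touching the silicon-based groups.

Step 22
Reactants: 34 C4' allylic alcohol
Product: 35 protected epoxy diol with (1'S,4'R,5'R,6'R) configuration (epoxide cis to the C4' hydroxyl, trans to the C1' silyloxy group)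
Conditions: VO(acac)2 (cat.), t-BuOOH, CH2Cl2, 0 °C → rt
Reagents that add atoms: tert-butyl hydroperoxide (CC(C)(C)OO)
Why: Vanadium-catalysed hydroxyl-directed epoxidation, in which the vanadate ester of the C4' allylic alcohol delivers oxygen to the syn face of C5'=C6' (the face opposite the earlier temporary epoxide) while the undirected C3=C4 alkene does not react.

Step 23
Reactants: 35 protected epoxy diol
Product: 36 N–H pyridone: 3-acyl-4-hydroxy-5-[(1'S,4'R,5'R,6'R)-5',6'-epoxy-1',4'-dihydroxycyclohexyl]pyridin-2(1H)-one carrying the octalin acyl group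
Conditions: n-Bu4NF, THF, 0 → 40 °C; aq. NH4Cl
Reagents that add atoms: none
Why: Fluoride-induced desilylation, in which attack at silicon cleaves the triethylsilyl ether and fragments both 2-(trimethylsilyl)ethyl ethers (loss of ethene) to the 4-hydroxy-2-pyridone, whose acidity buffers the medium so that the epoxy alcohol is kept.

Step 24
Reactants: 36 N–H pyridone
Product: 38 fischerin, via tetrakis(trimethylsilyl) derivative 37 (not isolated)
Conditions: (Me3Si)2NH, Me3SiCl (cat.), 60 °C; then MoO5·py·HMPA, CH2Cl2, rt; aq. Na4EDTA; citric acid, MeOH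
Reagents that add atoms: oxodiperoxomolybdenum pyridine HMPA complex, MoO5·py·HMPA (O=[Mo]12(OO1)OO2.c1ccncc1.CN(C)P(=O)(N(C)C)N(C)C)
Why: N-Hydroxylation of a 2-pyridone through its O-silyl imidate, in which silylation makes the ring nitrogen nucleophilic and masks the hydroxyls, the molybdenum peroxide transfers one oxygen to nitrogen and the mild acidic work-up removes the silyl groups, the isolated C3=C4 alkene reacting only slowly with this peroxide and no stereocentre being touched.

Compound list
1 | cis-cyclohexane-1,2-dicarboxylic anhydride (meso) | O=C1OC(=O)[C@H]2CCCC[C@@H]12 | starting material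
2 | (1R,2S)-2-(methoxycarbonyl)cyclohexane-1-carboxylic acid | OC(=O)[C@@H]1CCCC[C@@H]1C(=O)OC | intermediate
3 | isobutyl carbonic mixed anhydride of 2 | CC(C)COC(=O)OC(=O)[C@@H]1CCCC[C@@H]1C(=O)OC | intermediate
4 | methyl (1S,2R)-2-(diazoacetyl)cyclohexane-1-carboxylate | [N-]=[N+]=CC(=O)[C@@H]1CCCC[C@@H]1C(=O)OC | intermediate
5 | methyl (1S,2S)-2-(2-oxoethenyl)cyclohexane-1-carboxylate (ketene) | O=C=C[C@@H]1CCCC[C@@H]1C(=O)OC | intermediate
6 | methyl (1S,2S)-2-(2-tert-butoxy-2-oxoethyl)cyclohexane-1-carboxylate | CC(C)(C)OC(=O)C[C@@H]1CCCC[C@@H]1C(=O)OC | intermediate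
7 | tert-butyl 2-[(1S,2S)-2-[methoxy(methyl)carbamoyl]cyclohexyl]acetate | CC(C)(C)OC(=O)C[C@@H]1CCCC[C@@H]1C(=O)N(C)OC | intermediate
8 | 1-propynylmagnesium bromide | CC#C[Mg]Br | starting material
9 | tert-butyl 2-[(1S,2S)-2-(but-2-ynoyl)cyclohexyl]acetate | CC(C)(C)OC(=O)C[C@@H]1CCCC[C@@H]1C(=O)C#CC | intermediate
10 | tert-butyl 2-[(1S,2S)-2-[(1R)-1-hydroxybut-2-yn-1-yl]cyclohexyl]acetate | CC(C)(C)OC(=O)C[C@@H]1CCCC[C@@H]1[C@@H](O)C#CC | intermediate
11 | 2-[(1S,2S)-2-[(1R)-1-hydroxybut-2-yn-1-yl]cyclohexyl]acetic acid | OC(=O)C[C@@H]1CCCC[C@@H]1[C@@H](O)C#CC | intermediate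
12 | (1R,4aS,8aS)-1-(prop-1-yn-1-yl)octahydro-3H-isochromen-3-one | CC#C[C@@H]1OC(=O)C[C@@H]2CCCC[C@H]12 | intermediate
13 | (1S,4aS,8aS)-1-[(Z)-prop-1-en-1-yl]octahydro-3H-isochromen-3-one | C/C=C\[C@@H]1OC(=O)C[C@@H]2CCCC[C@H]12 | intermediate
14 | tert-butyldimethylsilyl ketene acetal of 13 | C/C=C\[C@@H]1OC(O[Si](C)(C)C(C)(C)C)=C[C@@H]2CCCC[C@H]12 | intermediate
15 | tert-butyldimethylsilyl ester of 16 | C[C@H]1C=C[C@H]2CCCC[C@H]2[C@@H]1C(=O)O[Si](C)(C)C(C)(C)C | intermediate
16 | (1R,2S,4aR,8aR)-2-methyl-1,2,4a,5,6,7,8,8a-octahydronaphthalene-1-carboxylic acid | C[C@H]1C=C[C@H]2CCCC[C@H]2[C@@H]1C(=O)O | intermediate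
17 | [(1R,2S,4aR,8aR)-2-methyl-1,2,4a,5,6,7,8,8a-octahydronaphthalen-1-yl]methanol | C[C@H]1C=C[C@H]2CCCC[C@H]2[C@@H]1CO | intermediate
18 | (1R,2S,4aR,8aR)-2-methyl-1,2,4a,5,6,7,8,8a-octahydronaphthalene-1-carbaldehyde | C[C@H]1C=C[C@H]2CCCC[C@H]2[C@@H]1C=O | intermediate
19 | 5-bromo-2,4-dichloropyridine | Clc1cc(Cl)c(Br)cn1 | starting material
20 | 5-bromo-2-chloro-4-[2-(trimethylsilyl)ethoxy]pyridine | C[Si](C)(C)CCOc1cc(Cl)ncc1Br | intermediate
21 | 5-bromo-2,4-bis[2-(trimethylsilyl)ethoxy]pyridine | C[Si](C)(C)CCOc1cc(OCC[Si](C)(C)C)c(Br)cn1 | intermediate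
22 | 1,4-dioxaspiro[4.5]dec-6-en-8-one | O=C1C=CC2(CC1)OCCO2 | starting material
23 | (8R)-1,4-dioxaspiro[4.5]dec-6-en-8-ol | O[C@H]1C=CC2(CC1)OCCO2 | intermediate
24 | (8R)-8-[(4-methoxybenzyl)oxy]-1,4-dioxaspiro[4.5]dec-6-ene | COc1ccc(CO[C@H]2C=CC3(CC2)OCCO3)cc1 | intermediate
25 | (4R)-4-[(4-methoxybenzyl)oxy]cyclohex-2-en-1-one | O=C1CC[C@@H](OCc2ccc(OC)cc2)C=C1 | intermediate
26 | (2S,3S,4R)-2,3-epoxy-4-[(4-methoxybenzyl)oxy]cyclohexan-1-one | O=C1CC[C@@H](OCc2ccc(OC)cc2)[C@@H]2O[C@H]12 | intermediate
27 | 5-lithio-2,4-bis[2-(trimethylsilyl)ethoxy]pyridine | C[Si](C)(C)CCOc1cc(OCC[Si](C)(C)C)c([Li])cn1 | intermediate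
28 | lithium alkoxide of the aryl adduct (C1' oxygen cis to the epoxide) | C[Si](C)(C)CCOc1cc(OCC[Si](C)(C)C)c(cn1)[C@@]1(O[Li])CC[C@@H](OCc2ccc(OC)cc2)[C@@H]2O[C@@H]21 | intermediate
29 | 5-[(1'S,4'R,5'S,6'S)-5',6'-epoxy-4'-(4-methoxybenzyloxy)-1'-(triethylsilyloxy)cyclohexyl]-2,4-bis[2-(trimethylsilyl)ethoxy]pyridine | C[Si](C)(C)CCOc1cc(OCC[Si](C)(C)C)c(cn1)[C@@]1(O[Si](CC)(CC)CC)CC[C@@H](OCc2ccc(OC)cc2)[C@@H]2O[C@@H]21 | intermediate
30 | 5-[(1'R,4'R)-4'-(4-methoxybenzyloxy)-1'-(triethylsilyloxy)cyclohex-5'-en-1'-yl]-2,4-bis[2-(trimethylsilyl)ethoxy]pyridine | C[Si](C)(C)CCOc1cc(OCC[Si](C)(C)C)c(cn1)[C@@]1(O[Si](CC)(CC)CC)CC[C@@H](OCc2ccc(OC)cc2)C=C1 | intermediate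
31 | 3-lithio derivative of 30 | [Li]c1c(OCC[Si](C)(C)C)ncc([C@@]2(O[Si](CC)(CC)CC)CC[C@@H](OCc3ccc(OC)cc3)C=C2)c1OCC[Si](C)(C)C | intermediate
32 | secondary carbinol from 31 and 18 (epimer mixture at the carbinol carbon) | C[C@H]1C=C[C@H]2CCCC[C@H]2[C@@H]1C(O)c1c(OCC[Si](C)(C)C)ncc([C@@]2(O[Si](CC)(CC)CC)CC[C@@H](OCc3ccc(OC)cc3)C=C2)c1OCC[Si](C)(C)C | intermediate
33 | fully assembled 3-acylpyridine (C4' PMB ether, C1' triethylsilyl ether) | C[C@H]1C=C[C@H]2CCCC[C@H]2[C@@H]1C(=O)c1c(OCC[Si](C)(C)C)ncc([C@@]2(O[Si](CC)(CC)CC)CC[C@@H](OCc3ccc(OC)cc3)C=C2)c1OCC[Si](C)(C)C | intermediate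
34 | 3-acylpyridine with free C4' allylic alcohol | C[C@H]1C=C[C@H]2CCCC[C@H]2[C@@H]1C(=O)c1c(OCC[Si](C)(C)C)ncc([C@@]2(O[Si](CC)(CC)CC)CC[C@@H](O)C=C2)c1OCC[Si](C)(C)C | intermediate
35 | protected epoxy diol, (1'S,4'R,5'R,6'R) | C[C@H]1C=C[C@H]2CCCC[C@H]2[C@@H]1C(=O)c1c(OCC[Si](C)(C)C)ncc([C@@]2(O[Si](CC)(CC)CC)CC[C@@H](O)[C@H]3O[C@H]32)c1OCC[Si](C)(C)C | intermediate
36 | N–H pyridone (N-deoxyfischerin) | C[C@H]1C=C[C@H]2CCCC[C@H]2[C@@H]1C(=O)c1c(O)c([C@@]2(O)CC[C@@H](O)[C@H]3O[C@H]32)c[nH]c1=O | intermediate
37 | tetrakis(trimethylsilyl) derivative of 36 (2- and 4-silyloxypyridine, both carbinols silylated) | C[C@H]1C=C[C@H]2CCCC[C@H]2[C@@H]1C(=O)c1c(O[Si](C)(C)C)c([C@@]2(O[Si](C)(C)C)CC[C@@H](O[Si](C)(C)C)[C@H]3O[C@H]32)cnc1O[Si](C)(C)C | intermediate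
38 | fischerin | C[C@H]1C=C[C@H]2CCCC[C@H]2[C@@H]1C(=O)c1c(O)c([C@@]2(O)CC[C@@H](O)[C@H]3O[C@H]32)cn(O)c1=O | target

Total step count: 24. Longest linear sequence: 17 steps (steps 1–11 to aldehyde 18, then steps 19–24).

Steps most likely to fail

Step 9. In the enforced boat the (Z)-methyl group is pressed against C8, so the rearrangement may be too slow and the silyl ketene acetal may be lost by desilylation back to the lactone or by C-silylation before the C1–C2 bond forms. The fallback relieves this contact by rearranging the C4-epimeric lactone with an (E)-propenyl group and correcting C1 afterwards by equilibration. It sets out from ynone 9. Reduction with (S)-2-methyl-CBS-oxazaborolidine and BH3·SMe2 should give tert-butyl 2-[(1S,2S)-2-[(1S)-1-hydroxybut-2-yn-1-yl]cyclohexyl]acetate F1. LiAlH4 in refluxing THF reduces the ester and, by trans-hydroalumination of the propargylic alkoxide, the alkyne, giving the (E)-allylic diol F2. TEMPO/PhI(OAc)2 oxidative lactonisation of the primary alcohol onto the secondary one gives the (E)-propenyl lactone F3. Under the conditions of step 9 its silyl ketene acetal F4 rearranges through a boat in which the methyl group and ring B both point towards the lactone bridge and no longer meet, giving the silyl ester F5 and, after hydrolysis, the acid F6, which has C2, C4a and C8a as in 16 and C1 inverted. LiAlH4 gives the alcohol F7, Swern oxidation the all-cis aldehyde F8, and DBU equilibration moves the formyl group trans to both neighbours, which rejoins the route at aldehyde 18.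

Step 24. Oxygen transfer from the molybdenum peroxide to the hindered ring nitrogen may be slow, the silyl groups may be lost before the oxidation, or the C3=C4 alkene may be epoxidised in competition. The fallback forms the N–O bond before the pyridone is unmasked. It sets out from 35. Na2WO4 (cat.) with H2O2 in MeOH, a peroxide system that oxidises pyridine nitrogen and leaves unactivated alkenes alone in neutral solution, should give the pyridine N-oxide F9. Treatment with n-Bu4NF then removes the triethylsilyl group and both 2-(trimethylsilyl)ethyl groups, and loss of the 2-O-alkyl group from the N-oxide gives the 1-hydroxy-2-pyridone directly, which rejoins the route at fischerin 38.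

Step 18. After single-electron opening of the epoxide the organotitanium intermediate may expel the neighbouring silyloxy or PMB-oxy group instead of the titanium-bound oxygen, or the radical may be reduced to an alcohol. The fallback is a two-electron route through a halohydrin and sets out from 29. MgI2 in Et2O/toluene at −20 °C opens the oxirane trans-diaxially to the iodohydrin F10 (either regioisomer leads to the same alkene). MsCl/Et3N gives the iodo mesylate F11, and Zn dust in DMF effects reductive anti-elimination, which rejoins the route at alkene 30.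

Further compounds
F1 | step 9 | tert-butyl 2-[(1S,2S)-2-[(1S)-1-hydroxybut-2-yn-1-yl]cyclohexyl]acetate | CC(C)(C)OC(=O)C[C@@H]1CCCC[C@@H]1[C@H](O)C#CC
F2 | step 9 | 2-[(1S,2S)-2-[(1R,2E)-1-hydroxybut-2-en-1-yl]cyclohexyl]ethan-1-ol | OCC[C@@H]1CCCC[C@@H]1[C@H](O)/C=C/C
F3 | step 9 | (1R,4aS,8aS)-1-[(E)-prop-1-en-1-yl]octahydro-3H-isochromen-3-one | C/C=C/[C@H]1OC(=O)C[C@@H]2CCCC[C@H]12
F4 | step 9 | tert-butyldimethylsilyl ketene acetal of F3 | C/C=C/[C@H]1OC(O[Si](C)(C)C(C)(C)C)=C[C@@H]2CCCC[C@H]12
F5 | step 9 | tert-butyldimethylsilyl ester of F6 | C[C@H]1C=C[C@H]2CCCC[C@H]2[C@H]1C(=O)O[Si](C)(C)C(C)(C)C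
F6 | step 9 | (1S,2S,4aR,8aR)-2-methyl-1,2,4a,5,6,7,8,8a-octahydronaphthalene-1-carboxylic acid | C[C@H]1C=C[C@H]2CCCC[C@H]2[C@H]1C(=O)O
F7 | step 9 | [(1S,2S,4aR,8aR)-2-methyl-1,2,4a,5,6,7,8,8a-octahydronaphthalen-1-yl]methanol | C[C@H]1C=C[C@H]2CCCC[C@H]2[C@H]1CO
F8 | step 9 | (1S,2S,4aR,8aR)-2-methyl-1,2,4a,5,6,7,8,8a-octahydronaphthalene-1-carbaldehyde | C[C@H]1C=C[C@H]2CCCC[C@H]2[C@H]1C=O
F9 | step 24 | pyridine N-oxide of 35 | C[C@H]1C=C[C@H]2CCCC[C@H]2[C@@H]1C(=O)c1c(OCC[Si](C)(C)C)[n+]([O-])cc([C@@]2(O[Si](CC)(CC)CC)CC[C@@H](O)[C@H]3O[C@H]32)c1OCC[Si](C)(C)C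
F10 | step 18 | iodohydrin from 29 (iodide at C5', hydroxyl at C6', trans) | C[Si](C)(C)CCOc1cc(OCC[Si](C)(C)C)c(cn1)[C@@]1(O[Si](CC)(CC)CC)CC[C@@H](OCc2ccc(OC)cc2)[C@@H](I)[C@@H]1O
F11 | step 18 | methanesulfonate of F10 | C[Si](C)(C)CCOc1cc(OCC[Si](C)(C)C)c(cn1)[C@@]1(O[Si](CC)(CC)CC)CC[C@@H](OCc2ccc(OC)cc2)[C@@H](I)[C@@H]1OS(C)(=O)=O
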